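**Retrosynthetic overview**

1. The target is disconnected at the aryl ether (Mitsunobu coupling of umbelliferone with a C11 alcohol); the 3‑hydroxydrima‑6,8(12)‑dien‑11‑ol comes from a methyl drima‑6,8‑dien‑11‑oate by deconjugative protonation (sets C9 and the exocyclic C8=C12) and ester reduction.
2. The dienoate comes from carbonylation of a C9 dienyl triflate, i.e. from a C9 ketone in ring B; the ring B unsaturation arises by excision of the isopropenyl group of carvone, and C12 is added as iodomethane.
3. Ring A (C3 ketone, later the axial alcohol) is made in one operation from three components: methyl isobutyrate (C3–C4), (S)‑carvone (ring B with C5 and C10) and phenyl vinyl sulfone (C1–C2); bond order C4–C5, C10–C1, then ring closure at C2–C3.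
4. Enabling feature: in ring A the oxygenated C3 and the C9 carbon of ring B are 1,5‑related across C4–C5–C10 (Michael retron of a 2‑methylcyclohexenone), C1–C2 is an unsubstituted two‑carbon bridge between nucleophilic C10 and electrophilic C3, and the quaternary C4 and C10 leave C2 as the only enolisable position next to C3.
5. Ring order: ring B is bought in as carvone, ring A is closed in step 1, the coumarin is attached last.

Key step: step 1

Remark on conventions: drimane numbering is used (ring A = C1–C5, C10; ring B = C5–C10; C11 on C9; C12 on C8), drawn with ring A on the left and C1 at the top. In this orientation all bicyclic compounds have the C10 methyl down and H‑5 up (ent‑drimane series); the target is (3S,5S,9R,10R). C2 (next to the sulfone) and C8 of compound 11 are labile or transient centres, and their SMILES show the expected major epimer. Compounds 1, 2, 3 and 20 are commercial.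

**Step 1**
Reactants: 1 (S)‑(+)‑carvone; 2 methyl isobutyrate; 3 phenyl vinyl sulfone
Product: 7 7‑isopropenyl‑2‑(phenylsulfonyl)‑11,12‑dinor‑ent‑drimane‑3,9‑dione, via lithium ester enolate 4 (not isolated), via Michael adduct enolate 5 (not isolated), via sulfonyl carbanion 6 (not isolated)
Conditions: LiN(i‑Pr)2 (LDA, 1.05 equiv), 2, THF, −78 °C; then 1, DMPU, −78 → −30 °C; then 3 (1.0 equiv), −78 °C → rt; aq. NH4Cl
Reagents that add atoms: none
Why: The tetrasubstituted ester enolate 4 adds 1,4 to C5 of carvone by axial attack anti to the C7 isopropenyl group and gives the regiodefined enolate 5; 5 adds through C10 to phenyl vinyl sulfone anti to the now pseudoaxial C5 side chain, which creates the quaternary C10 and the α‑sulfonyl carbanion 6, and 6 attacks the ester carbonyl C3 in a Dieckmann‑type acylation that closes ring A at the C2–C3 bond. The closest known reaction type is the sequential Michael–Michael–ring‑closure (MIMIRC) annulation of lithium enolates with cycloalkenones and vinyl acceptors, terminated as in a tandem Michael–Dieckmann reaction. Ring A closes in the 6‑exo‑trig mode, while ring B enters intact as the cyclohexenone. C5 is controlled by the C7 stereocentre of carvone (trans addition), C10 by C5 (trans alkylation, hence the trans ring fusion), and C2 is a labile centre that should settle equatorial and is erased later. The step needs 1,4‑ over 1,2‑addition (α,α‑disubstituted enolate, DMPU), acylation of 6 in preference to oligomerisation of 3 (six‑membered intramolecular transition state, one equivalent of 3) and irreversibility (deprotonation of the acidic β‑keto sulfone, which can enolise only towards C2 because C4 is quaternary).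

**Step 2**
Reactants: 7 7‑isopropenyl‑2‑(phenylsulfonyl)‑11,12‑dinor‑ent‑drimane‑3,9‑dione
Product: 9 2‑(phenylsulfonyl)‑11,12‑dinor‑ent‑drim‑7‑ene‑3,9‑dione, via methoxy hydroperoxide 8 (not isolated)
Conditions: O3, CH2Cl2/MeOH, −78 °C; N2 purge; then FeSO4·7H2O, Cu(OAc)2·H2O, MeOH, −20 °C → rt
Reagents that add atoms: none
Why: Criegee ozonolysis in methanol should give the α‑methoxy hydroperoxide 8, which divalent iron cleaves to an alkoxy radical that loses methyl acetate by β‑scission, and divalent copper oxidises the C7 radical to the alkene towards the acidic H‑8 (Schreiber‑type dealkenylation of carvone‑derived cyclohexanones to cyclohexenones); the β‑keto sulfone is a keto tautomer and inert to ozone, and any β,γ‑isomer converges in step 3.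

**Step 3**
Reactants: 9 2‑(phenylsulfonyl)‑11,12‑dinor‑ent‑drim‑7‑ene‑3,9‑dione
Product: 11 2‑(phenylsulfonyl)‑11‑nor‑ent‑drim‑6‑ene‑3,9‑dione, via dilithium dienolate 10 (not isolated)
Conditions: LiN(i‑Pr)2 (2.2 equiv), THF, −78 °C; MeI (1.05 equiv), −78 → −40 °C; aq. NH4Cl
Reagents that add atoms: iodomethane CI
Why: The first equivalent of base masks C3 as the β‑keto sulfone enolate and the second removes H‑6 (no α'‑proton exists at quaternary C10) to give the extended dienolate 10, which is methylated kinetically at the α‑carbon C8 anti to the axial C10 methyl (deconjugative α‑alkylation of an enone dienolate); this installs C12 and places the double bond at C6=C7, and the C8 configuration is lost again in step 4.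

**Step 4**
Reactants: 11 2‑(phenylsulfonyl)‑11‑nor‑ent‑drim‑6‑ene‑3,9‑dione
Product: 13 3‑oxo‑2‑(phenylsulfonyl)‑11‑nor‑ent‑drima‑6,8‑dien‑9‑yl trifluoromethanesulfonate, via dipotassium dienolate 12 (not isolated)
Conditions: KN(SiMe3)2 (2.2 equiv), THF, −78 °C; PhNTf2 (1.1 equiv), −78 → 0 °C; aq. NH4Cl
Reagents that add atoms: N‑phenylbis(trifluoromethanesulfonimide) O=S(=O)(N(c1ccccc1)S(=O)(=O)C(F)(F)F)C(F)(F)F
Why: Removal of the doubly activated H‑8 (α to the ketone and allylic) gives the fully substituted dienolate 12, the only enolate the C9 ketone can form, and this reactive potassium dienolate is O‑sulfonylated (enol triflate formation) while the stabilised β‑keto sulfone enolate stays untouched at low temperature.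

**Step 5**
Reactants: 13 3‑oxo‑2‑(phenylsulfonyl)‑11‑nor‑ent‑drima‑6,8‑dien‑9‑yl trifluoromethanesulfonate
Product: 14 methyl 3‑oxo‑2‑(phenylsulfonyl)‑ent‑drima‑6,8‑dien‑11‑oate
Conditions: CO (1 atm), Pd(OAc)2 (5 mol %), dppf, Et3N, MeOH/DMF, 60 °C
Reagents that add atoms: carbon monoxide [C-]#[O+]; methanol CO
Why: Oxidative addition of zerovalent palladium into the enol triflate, CO insertion and methanolysis of the acyl palladium (alkoxycarbonylation of an enol triflate) install C11 at the ester level on the hindered C9 without touching the diene or the β‑keto sulfone.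

**Step 6**
Reactants: 14 methyl 3‑oxo‑2‑(phenylsulfonyl)‑ent‑drima‑6,8‑dien‑11‑oate
Product: 15 methyl 3‑oxo‑ent‑drima‑6,8‑dien‑11‑oate
Conditions: aluminium amalgam (Al/Hg), THF/H2O (9:1), 0 °C → rt
Reagents that add atoms: none
Why: Two‑electron reduction of the β‑keto sulfone cleaves the C2–S bond with loss of benzenesulfinate (reductive desulfonylation), leaving the C3 ketone with C2 as CH2, and the hindered dienoate should not be reduced under these mild conditions.

**Step 7**
Reactants: 15 methyl 3‑oxo‑ent‑drima‑6,8‑dien‑11‑oate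
Product: 16 methyl (3S)‑3‑hydroxy‑ent‑drima‑6,8‑dien‑11‑oate (axial hydroxyl, cis to H‑5)
Conditions: LiBH(s‑Bu)3 (L‑Selectride, 1.3 equiv), THF, −78 °C; aq. NH4Cl
Reagents that add atoms: none
Why: The bulky hydride attacks the 4,4‑dimethyl‑3‑ketone from the equatorial direction because the axial trajectory is blocked by the axial hydrogens at C1 and C5, which should give the axial (3S) alcohol as is usual for 4,4‑dimethyl‑3‑oxo terpenoids; the twisted tetrasubstituted dienoate is not attacked at −78 °C.

**Step 8**
Reactants: 16 methyl (3S)‑3‑hydroxy‑ent‑drima‑6,8‑dien‑11‑oate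
Product: 18 methyl (3S,9R)‑3‑hydroxy‑ent‑drima‑6,8(12)‑dien‑11‑oate, via dilithium dienolate 17 (not isolated)
Conditions: LiN(i‑Pr)2 (3 equiv), THF/DMPU, −78 °C; cannulate into AcOH/THF, −78 °C
Reagents that add atoms: none
Why: After deprotonation of the hydroxyl, the base bound to the ester removes a proton from the C12 methyl, which is cis to the ester, and kinetic protonation of the cross‑conjugated dienolate 17 at the α‑carbon C9 from the face opposite to the axial C10 methyl should give the β,γ‑unsaturated ester with the exocyclic C8=C12 bond and the equatorial (9R) ester (deconjugative protonation, as in the deconjugation of β‑cyclogeranate‑type esters).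

**Step 9**
Reactants: 18 methyl (3S,9R)‑3‑hydroxy‑ent‑drima‑6,8(12)‑dien‑11‑oate
Product: 19 (3S,5S,9R,10R)‑drima‑6,8(12)‑diene‑3,11‑diol
Conditions: i‑Bu2AlH (3.5 equiv), CH2Cl2, −78 → −20 °C; Rochelle salt
Reagents that add atoms: none
Why: Non‑basic hydride reduction of the ester gives the primary alcohol without epimerising C9 or moving the exocyclic double bond back into conjugation.

**Step 10**
Reactants: 19 (3S,5S,9R,10R)‑drima‑6,8(12)‑diene‑3,11‑diol; 20 umbelliferone
Product: 21 7‑{[(3S,5S,9R,10R)‑3‑hydroxydrima‑6,8(12)‑dien‑11‑yl]oxy}‑2H‑chromen‑2‑one (target)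
Conditions: PPh3, DIAD, THF, 0 °C → rt
Reagents that add atoms: none
Why: Mitsunobu etherification activates only the primary C11 hydroxyl, which the acidic phenol displaces by SN2, while the axial neopentyl‑type C3 hydroxyl does not react.

**Compound list**

1 | (S)‑(+)‑carvone, (5S)‑2‑methyl‑5‑(prop‑1‑en‑2‑yl)cyclohex‑2‑en‑1‑one | CC1=CC[C@@H](CC1=O)C(C)=C | starting material
2 | methyl isobutyrate (methyl 2‑methylpropanoate) | COC(=O)C(C)C | starting material
3 | phenyl vinyl sulfone | C=CS(=O)(=O)c1ccccc1 | starting material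
4 | lithium enolate of methyl isobutyrate (not isolated) | COC(O[Li])=C(C)C | intermediate
5 | lithium enolate (C9–OLi, C9=C10) of the 1,4‑adduct; CMe2CO2Me on C5 trans to the C7 isopropenyl group (not isolated) | C1[C@@H](C(C)=C)C[C@H](C(C)(C)C(=O)OC)C(C)=C1O[Li] | intermediate
6 | α‑lithio sulfone; cyclohexanone with quaternary C10 carrying CH2CH(Li)SO2Ph trans to the C5 side chain (not isolated) | C1[C@@H](C(C)=C)C[C@H](C(C)(C)C(=O)OC)[C@@](C)(CC([Li])S(=O)(=O)c2ccccc2)C1=O | intermediate
7 | 7‑isopropenyl‑2‑(phenylsulfonyl)‑11,12‑dinor‑ent‑drimane‑3,9‑dione (trans‑decalin; isopropenyl cis to H‑5, sulfonyl equatorial) | C1[C@@H](C(C)=C)C[C@@H]2C(C)(C)C(=O)[C@@H](S(=O)(=O)c3ccccc3)C[C@@]2(C)C1=O | intermediate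
8 | α‑methoxy hydroperoxide at the former isopropenyl carbon on C7 (not isolated) | C1[C@@H](C(C)(OC)OO)C[C@@H]2C(C)(C)C(=O)[C@@H](S(=O)(=O)c3ccccc3)C[C@@]2(C)C1=O | intermediate
9 | 2‑(phenylsulfonyl)‑11,12‑dinor‑ent‑drim‑7‑ene‑3,9‑dione | C1=CC[C@@H]2C(C)(C)C(=O)[C@@H](S(=O)(=O)c3ccccc3)C[C@@]2(C)C1=O | intermediate
10 | dilithium species: C2=C3 enolate of the β‑keto sulfone and C9–O dienolate (C9=C8, C7=C6) (not isolated) | C=1C=C[C@@H]2C(C)(C)C(O[Li])=C(S(=O)(=O)c3ccccc3)C[C@@]2(C)C=1O[Li] | intermediate
11 | 2‑(phenylsulfonyl)‑11‑nor‑ent‑drim‑6‑ene‑3,9‑dione (C8 methyl cis to H‑5) | C[C@H]1C=C[C@@H]2C(C)(C)C(=O)[C@@H](S(=O)(=O)c3ccccc3)C[C@@]2(C)C1=O | intermediate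
12 | dipotassium species: β‑keto sulfone enolate and C9–O dienolate bearing the C8 methyl (not isolated) | CC=1C=C[C@@H]2C(C)(C)C(O[K])=C(S(=O)(=O)c3ccccc3)C[C@@]2(C)C=1O[K] | intermediate
13 | 3‑oxo‑2‑(phenylsulfonyl)‑11‑nor‑ent‑drima‑6,8‑dien‑9‑yl trifluoromethanesulfonate | CC=1C=C[C@@H]2C(C)(C)C(=O)[C@@H](S(=O)(=O)c3ccccc3)C[C@@]2(C)C=1OS(=O)(=O)C(F)(F)F | intermediate
14 | methyl 3‑oxo‑2‑(phenylsulfonyl)‑ent‑drima‑6,8‑dien‑11‑oate | CC=1C=C[C@@H]2C(C)(C)C(=O)[C@@H](S(=O)(=O)c3ccccc3)C[C@@]2(C)C=1C(=O)OC | intermediate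
15 | methyl 3‑oxo‑ent‑drima‑6,8‑dien‑11‑oate | CC=1C=C[C@@H]2C(C)(C)C(=O)CC[C@@]2(C)C=1C(=O)OC | intermediate
16 | methyl (3S)‑3‑hydroxy‑ent‑drima‑6,8‑dien‑11‑oate (axial OH) | CC=1C=C[C@@H]2C(C)(C)[C@@H](O)CC[C@@]2(C)C=1C(=O)OC | intermediate
17 | dilithium species: C3 alkoxide and ester dienolate (C11=C9, C8=C12) (not isolated) | C=C1C=C[C@@H]2C(C)(C)[C@@H](O[Li])CC[C@@]2(C)C1=C(OC)O[Li] | intermediate
18 | methyl (3S,9R)‑3‑hydroxy‑ent‑drima‑6,8(12)‑dien‑11‑oate | C=C1C=C[C@@H]2C(C)(C)[C@@H](O)CC[C@@]2(C)[C@@H]1C(=O)OC | intermediate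
19 | (3S,5S,9R,10R)‑drima‑6,8(12)‑diene‑3,11‑diol | C=C1C=C[C@@H]2C(C)(C)[C@@H](O)CC[C@@]2(C)[C@@H]1CO | intermediate
20 | umbelliferone (7‑hydroxy‑2H‑chromen‑2‑one) | O=c1ccc2ccc(O)cc2o1 | starting material
21 | 7‑{[(1R,4aS,6S,8aR)‑6‑hydroxy‑5,5,8a‑trimethyl‑2‑methylidene‑1,2,4a,5,6,7,8,8a‑octahydronaphthalen‑1‑yl]methoxy}‑2H‑chromen‑2‑one | C=C1C=C[C@@H]2C(C)(C)[C@@H](O)CC[C@@]2(C)[C@@H]1COc1ccc2ccc(=O)oc2c1 | target

**Step count:** 10 steps in total; longest linear sequence 10 steps (from 1).

**Steps most likely to fail and fallbacks**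

Step 1. The cascade may stall before ring closure: the carbanion can be quenched by proton transfer from C8, the ester enolate can add 1,2 to or enolise carvone, and the vinyl sulfone can oligomerise. The fallback sets out from 1 and separates the three events. Mukaiyama–Michael addition of commercial 1‑methoxy‑2‑methyl‑1‑(trimethylsilyloxy)propene to 1 (Me3SiOTf cat., CH2Cl2, −78 °C) gives the trimethylsilyl enol ether F1. MeLi in THF liberates enolate 5 from it, and alkylation with 3 followed by a proton quench gives the open keto ester sulfone F2. KOt‑Bu in THF then effects the same C2–C3 acylation and returns to the route at 7.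

Step 2. The radical fragmentation may give poor mass balance: the C7 radical can be reduced or trapped by acetate instead of being oxidised to the alkene. The fallback sets out from 7 and removes the isopropenyl group by polar steps. OsO4 (cat.)/NaIO4 cleaves it to the methyl ketone F3. Baeyer–Villiger oxidation with m‑CPBA (migration of secondary C7 with retention) gives the C7 acetate F4, and DBU eliminates acetic acid by E1cB to return to the route at 9.

Step 8. Protonation of the dienolate may occur at C12 (return to the conjugated ester), deprotonation may compete at C5, or the product may reconjugate or epimerise during work‑up. The fallback sets out from 16 and performs the deconjugation at the aldehyde level with in situ trapping. i‑Bu2AlH gives the conjugated dienyl diol F5, and MnO2 oxidises only the allylic primary alcohol to the dienal F6. Ac2O/Et3N/DMAP at 80 °C gives the dienol acetate 3‑acetate F7. NaBH4 in EtOH cleaves the enol acetate; the freed dienolate is protonated at C9 in the protic medium and the β,γ‑unsaturated aldehyde is reduced at once (the classical enol acetate–borohydride deconjugation of steroid enones), giving the 3‑acetate F8. K2CO3/MeOH removes the acetate and returns to the route at 19.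

**Further compounds**

F1 | step 1 | trimethylsilyl enol ether of the 1,4‑adduct of methyl isobutyrate and carvone | C1[C@@H](C(C)=C)C[C@H](C(C)(C)C(=O)OC)C(C)=C1O[Si](C)(C)C
F2 | step 1 | open keto ester sulfone: methyl 2‑methyl‑2‑[2‑methyl‑3‑oxo‑2‑(2‑phenylsulfonylethyl)‑5‑isopropenylcyclohexyl]propanoate | C1[C@@H](C(C)=C)C[C@H](C(C)(C)C(=O)OC)[C@@](C)(CCS(=O)(=O)c2ccccc2)C1=O
F3 | step 2 | 7‑acetyl‑2‑(phenylsulfonyl)‑11,12‑dinor‑ent‑drimane‑3,9‑dione | C1[C@@H](C(C)=O)C[C@@H]2C(C)(C)C(=O)[C@@H](S(=O)(=O)c3ccccc3)C[C@@]2(C)C1=O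
F4 | step 2 | 7‑acetoxy‑2‑(phenylsulfonyl)‑11,12‑dinor‑ent‑drimane‑3,9‑dione | C1[C@@H](OC(C)=O)C[C@@H]2C(C)(C)C(=O)[C@@H](S(=O)(=O)c3ccccc3)C[C@@]2(C)C1=O
F5 | step 8 | (3S)‑ent‑drima‑6,8‑diene‑3,11‑diol | CC=1C=C[C@@H]2C(C)(C)[C@@H](O)CC[C@@]2(C)C=1CO
F6 | step 8 | (3S)‑3‑hydroxy‑ent‑drima‑6,8‑dien‑11‑al | CC=1C=C[C@@H]2C(C)(C)[C@@H](O)CC[C@@]2(C)C=1C=O
F7 | step 8 | (3S)‑ent‑drima‑6,8(12),9(11)‑triene‑3,11‑diyl diacetate (dienol acetate) | C=C1C=C[C@@H]2C(C)(C)[C@@H](OC(C)=O)CC[C@@]2(C)C1=COC(C)=O
F8 | step 8 | (3S,9R)‑11‑hydroxy‑ent‑drima‑6,8(12)‑dien‑3‑yl acetate | C=C1C=C[C@@H]2C(C)(C)[C@@H](OC(C)=O)CC[C@@]2(C)[C@@H]1CO
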